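**Retrosynthetic overview**
- The target is a 14-membered carbocycle cis-fused to an α-methylene-γ-butyrolactone, with a trans-oxirane, an (E)-allylic tertiary alcohol and a secondary acetate.
- The last ring is the 14-membered one, closed by ring-closing metathesis between the vinyl carbinol and an allyl group; just before it the oxirane is made by Shi epoxidation of the (E)-trisubstituted alkene.
- The key disconnection is the bond between the lactone O–CH carbon and the lactone β-carbon: indium-mediated allylation of an α-hydroxy aldehyde with a (Z)-2-(bromomethyl)-2-alkenoate, then lactonisation.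
- The aldehyde fragment comes from Cu-catalysed opening of a (2S,3S)-epoxybutanol silyl ether (from crotyl alcohol) by a Grignard reagent made from (S)-linalool (from geraniol). The bromide fragment comes from pent-1-en-4-yne by carboalumination/oxirane opening, oxidation, aldol–elimination and SN2′ bromination.
- Ring order: γ-lactone, then oxirane, then the 14-membered ring.

Assumption: pent-1-en-4-yne and methyl 3-(dimethylamino)propanoate are bought; the allylindium reagent 28, whose exact constitution in water is not settled, is drawn as the trivalent indium dibromide.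

**Step 1**
Reactants: 1 geraniol
Product: 2 (2S,3S)-2,3-epoxy-3,7-dimethyloct-6-en-1-ol [(2S,3S)-2,3-epoxygeraniol]
Conditions: Ti(OiPr)4 (5 mol %), L-(+)-diethyl tartrate (7 mol %), t-BuOOH, 4 Å MS, CH2Cl2, −20 °C
Reagents that add atoms: tert-butyl hydroperoxide, CC(C)(C)OO
Why: Sharpless asymmetric epoxidation of the allylic alcohol; the titanium–L-tartrate complex delivers oxygen to one face and sets the future tertiary carbinol carbon (C3, S), leaving the remote alkene untouched.

**Step 2**
Reactants: 2 (2S,3S)-2,3-epoxygeraniol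
Product: 3 (2R,3S)-2,3-epoxy-1-iodo-3,7-dimethyloct-6-ene
Conditions: I2, PPh3, imidazole, CH2Cl2, 0 °C
Reagents that add atoms: iodine, II
Why: Appel-type (Garegg–Samuelsson) iodination of the primary alcohol under buffered conditions that leave the epoxide intact.

**Step 3**
Reactants: 3 (2R,3S)-2,3-epoxy-1-iodo-3,7-dimethyloct-6-ene
Product: 4 (S)-linalool [(3S)-3,7-dimethylocta-1,6-dien-3-ol]
Conditions: activated Zn dust, EtOH–AcOH (20:1), 60 °C
Reagents that add atoms: none
Why: Reductive elimination (zinc insertion into C–I, then β-elimination that opens the epoxide) gives the transposed tertiary allylic alcohol; the C–O bond at the stereocentre is never broken, so the configuration is kept.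

**Step 4**
Reactants: 4 (S)-linalool
Product: 5 (3S)-3,7-dimethyl-3-[(triethylsilyl)oxy]octa-1,6-diene
Conditions: Et3SiOTf, 2,6-lutidine, CH2Cl2, −78 → 0 °C
Reagents that add atoms: triethylsilyl trifluoromethanesulfonate, CC[Si](CC)(CC)OS(=O)(=O)C(F)(F)F
Why: Silyl ether formation with the reactive triflate protects the hindered tertiary alcohol for the organometallic steps.

**Step 5**
Reactants: 5 (3S)-3,7-dimethyl-3-[(triethylsilyl)oxy]octa-1,6-diene
Product: 7 (4S)-4-methyl-4-[(triethylsilyl)oxy]hex-5-en-1-ol, via aldehyde 6 (not isolated)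
Conditions: O3, pyridine (3 equiv), CH2Cl2, −78 °C (Sudan Red 7B end point); then NaBH4, MeOH, −78 → 0 °C
Reagents that add atoms: ozone, [O-][O+]=O
Why: Chemoselective ozonolysis: the electron-rich trisubstituted alkene reacts well before the hindered vinyl group next to the silyloxy-bearing quaternary carbon, and the aldehyde is reduced in the same pot.

**Step 6**
Reactants: 7 (4S)-4-methyl-4-[(triethylsilyl)oxy]hex-5-en-1-ol
Product: 8 (3S)-6-bromo-3-methyl-3-[(triethylsilyl)oxy]hex-1-ene
Conditions: CBr4, PPh3, 2,6-lutidine (cat.), CH2Cl2, 0 °C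
Reagents that add atoms: carbon tetrabromide, BrC(Br)(Br)Br
Why: Appel bromination of the primary alcohol under neutral conditions.

**Step 7**
Reactants: 9 (E)-but-2-en-1-ol (crotyl alcohol)
Product: 11 triethyl{[(2S,3S)-3-methyloxiran-2-yl]methoxy}silane, via epoxy alcohol 10 (not isolated)
Conditions: Ti(OiPr)4 (5 mol %), L-(+)-diisopropyl tartrate (6 mol %), t-BuOOH, 4 Å MS, CH2Cl2, −20 °C; then P(OMe)3; then Et3N, Et3SiCl, DMAP (cat.), −20 → 0 °C
Reagents that add atoms: tert-butyl hydroperoxide, CC(C)(C)OO; chlorotriethylsilane, CC[Si](Cl)(CC)CC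
Why: Sharpless asymmetric epoxidation sets both epoxide carbons (2S,3S); silylating in the same pot avoids isolating the volatile, water-soluble epoxy alcohol.

**Step 8**
Reactants: 8 (3S)-6-bromo-3-methyl-3-[(triethylsilyl)oxy]hex-1-ene, 11 triethyl{[(2S,3S)-3-methyloxiran-2-yl]methoxy}silane
Product: 13 (2R,3S,7S)-3,7-dimethyl-1,7-bis[(triethylsilyl)oxy]non-8-en-2-ol, via Grignard reagent 12 (not isolated)
Conditions: 8, Mg turnings, THF, rt; then CuI (10 mol %), −30 °C; then 11, −30 → 0 °C
Reagents that add atoms: none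
Why: Copper-catalysed SN2 opening of the epoxide by the Grignard reagent goes with inversion at the methyl-bearing carbon, which is less hindered and not deactivated by the silyloxymethyl group; this gives the syn 2-hydroxy-3-methyl array (2R,3S), and a silyl shift between the neighbouring oxygens would be harmless because step 9 silylates the remaining hydroxyl.

**Step 9**
Reactants: 13 (2R,3S,7S)-3,7-dimethyl-1,7-bis[(triethylsilyl)oxy]non-8-en-2-ol
Product: 14 (3S,7S,8R)-3,7-dimethyl-3,8,9-tris[(triethylsilyl)oxy]non-1-ene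
Conditions: Et3SiCl, imidazole, DMAP (cat.), DMF, 0 °C → rt
Reagents that add atoms: chlorotriethylsilane, CC[Si](Cl)(CC)CC
Why: Silyl ether formation at the secondary alcohol gives the tris-silyl ether needed for the selective oxidation that follows.

**Step 10**
Reactants: 14 (3S,7S,8R)-3,7-dimethyl-3,8,9-tris[(triethylsilyl)oxy]non-1-ene
Product: 15 (2R,3S,7S)-3,7-dimethyl-2,7-bis[(triethylsilyl)oxy]non-8-enal
Conditions: (COCl)2, DMSO, CH2Cl2, −78 → −30 °C; then Et3N, −78 → 0 °C
Reagents that add atoms: none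
Why: Under Swern conditions the primary triethylsilyl ether is cleaved and oxidised in place to the aldehyde while the secondary and tertiary silyl ethers survive, and the cold, brief base treatment keeps the α-stereocentre intact.

**Step 11**
Reactants: 16 pent-1-en-4-yne
Product: 19 (3E)-4-methylhepta-3,6-dien-1-ol, via alkenylalane 17 (not isolated), via lithium aluminate 18 (not isolated)
Conditions: Me3Al (2 equiv), Cp2ZrCl2 (0.25 equiv), CH2Cl2, 0 °C → rt; then n-BuLi, THF, −78 °C; then oxirane, −78 → 0 °C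
Reagents that add atoms: trimethylaluminium, C[Al](C)C; oxirane, C1CO1
Why: Negishi zirconium-catalysed carboalumination adds methyl and aluminium syn across the alkyne with the metal at the terminus, and the aluminate opens oxirane with retention, which fixes the (E)-trisubstituted alkene.

**Step 12**
Reactants: 19 (3E)-4-methylhepta-3,6-dien-1-ol
Product: 20 (3E)-4-methylhepta-3,6-dienal
Conditions: Dess–Martin periodinane, NaHCO3, CH2Cl2, 0 °C; used at once without chromatography
Reagents that add atoms: none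
Why: Buffered Dess–Martin oxidation gives the β,γ-unsaturated aldehyde without moving the double bond into conjugation.

**Step 13**
Reactants: 20 (3E)-4-methylhepta-3,6-dienal, 21 methyl 3-(dimethylamino)propanoate
Product: 23 methyl (5E)-2-[(dimethylamino)methyl]-3-hydroxy-6-methylnona-5,8-dienoate (diastereomer mixture), via lithium enolate 22 (not isolated)
Conditions: 21, LiN(iPr)2, THF, −78 °C; then 20, −78 °C, 15 min; AcOH quench at −78 °C
Reagents that add atoms: none
Why: Kinetic lithium ester enolate aldol addition at −78 °C outruns enolisation of the sensitive aldehyde; the two new stereocentres are erased in steps 14 and 15, so their configuration does not matter.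

**Step 14**
Reactants: 23 methyl (5E)-2-[(dimethylamino)methyl]-3-hydroxy-6-methylnona-5,8-dienoate
Product: 25 methyl (5E)-3-hydroxy-6-methyl-2-methylidenenona-5,8-dienoate (racemic at C3), via ammonium iodide 24 (not isolated)
Conditions: methyl iodide (MeI), MeOH, rt; evaporate; then K2CO3, CH2Cl2–H2O, rt
Reagents that add atoms: none
Why: Quaternisation of the amine and mild E1cB (Hofmann-type) loss of trimethylamine unveil the α-methylene ester, giving the Baylis–Hillman-type adduct without a long exposure of the aldehyde to an amine base.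

**Step 15**
Reactants: 25 methyl (5E)-3-hydroxy-6-methyl-2-methylidenenona-5,8-dienoate
Product: 26 methyl (2Z,5E)-2-(bromomethyl)-6-methylnona-2,5,8-trienoate
Conditions: N-bromosuccinimide, Me2S, CH2Cl2, 0 °C → rt
Reagents that add atoms: N-bromosuccinimide, O=C1CCC(=O)N1Br
Why: SN2′ bromination through the alkoxysulfonium salt (Corey–Kim-type reagent) transposes the allylic system to the favoured (Z)-2-(bromomethyl)-2-alkenoate; no free bromine is present, so the other alkenes are untouched.

**Step 16 (key fragment coupling)**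
Reactants: 15 (2R,3S,7S)-3,7-dimethyl-2,7-bis[(triethylsilyl)oxy]non-8-enal, 26 methyl (2Z,5E)-2-(bromomethyl)-6-methylnona-2,5,8-trienoate
Product: 29 methyl (3S,4R,5R,6S,10S)-4,5-dihydroxy-6,10-dimethyl-2-methylidene-3-[(2E)-3-methylhexa-2,5-dien-1-yl]-10-[(triethylsilyl)oxy]dodec-11-enoate, via hydroxy aldehyde 27 (not isolated), via allylindium reagent 28 (not isolated)
Conditions: 15, AcOH–THF–H2O (3:1:1), rt; evaporate with toluene; then In powder (2 equiv), 26 (1.5 equiv), THF–H2O (1:1), rt
Reagents that add atoms: none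
Why: Indium-mediated Barbier-type carbonyl allylation in water: the γ-carbon of the allylindium from the (Z)-bromide attacks through a chair-like transition state (syn relation of the new carbinol and the new allylic stereocentre, the future cis-lactone), while trivalent indium chelated between the carbonyl oxygen and the freed α-hydroxyl directs attack to the face that gives the 1,2-syn diol; the tertiary silyl ether survives the mild acid.

**Step 17**
Reactants: 29 the diol ester
Product: 30 (4S,5R)-5-{(1R,2S,6S)-1-hydroxy-2,6-dimethyl-6-[(triethylsilyl)oxy]oct-7-en-1-yl}-3-methylidene-4-[(2E)-3-methylhexa-2,5-dien-1-yl]oxolan-2-one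
Conditions: TsOH·H2O (5 mol %), CH2Cl2, rt
Reagents that add atoms: none
Why: Acid-catalysed lactonisation through the γ-hydroxyl, which closes the five-membered ring faster and more favourably than the δ-hydroxyl could close a six-membered one; the syn adduct gives the cis-4,5-disubstituted α-methylene lactone.

**Step 18**
Reactants: 30 the hydroxy lactone
Product: 31 (1R,2S,6S)-2,6-dimethyl-1-{(2R,3S)-4-methylidene-3-[(2E)-3-methylhexa-2,5-dien-1-yl]-5-oxooxolan-2-yl}-6-[(triethylsilyl)oxy]oct-7-en-1-yl acetate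
Conditions: Ac2O, pyridine, DMAP (cat.), CH2Cl2, 0 °C → rt
Reagents that add atoms: acetic anhydride, CC(=O)OC(C)=O
Why: DMAP-catalysed acylation of the only free hydroxyl installs the acetate before the epoxide is introduced, so no free hydroxyl can later open the oxirane.

**Step 19**
Reactants: 31 the silyl ether acetate
Product: 32 (1R,2S,6S)-6-hydroxy-2,6-dimethyl-1-{(2R,3S)-4-methylidene-3-[(2E)-3-methylhexa-2,5-dien-1-yl]-5-oxooxolan-2-yl}oct-7-en-1-yl acetate
Conditions: HF·pyridine, pyridine, THF, 0 °C → rt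
Reagents that add atoms: none
Why: Buffered fluoride desilylation frees the tertiary allylic alcohol without ionising it and without touching the acetate or the lactone; it is done now because the later oxirane would not tolerate HF.

**Step 20**
Reactants: 32 the triene alcohol
Product: 33 (1R,2S,6S)-6-hydroxy-2,6-dimethyl-1-[(2R,3S)-3-{[(2R,3R)-3-methyl-3-(prop-2-en-1-yl)oxiran-2-yl]methyl}-4-methylidene-5-oxooxolan-2-yl]oct-7-en-1-yl acetate
Conditions: D-fructose-derived Shi ketone (3 equiv), Oxone (2KHSO5·KHSO4·K2SO4), NaHCO3, aq. Na2EDTA, MeCN, 0 °C (pH about 8)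
Reagents that add atoms: potassium peroxymonosulfate, [K+].[O-]S(=O)(=O)OO
Why: Shi asymmetric epoxidation: the chiral dioxirane attacks the electron-rich (E)-trisubstituted alkene through a spiro transition state and gives the (R,R)-oxirane under reagent control, while the monosubstituted alkenes and the electron-poor methylene lactone do not react.

**Step 21**
Reactants: 33 the epoxy diene
Product: 34 CNP0202356.4 (target)
Conditions: second-generation Grubbs catalyst RuCl2(=CHPh)(PCy3)(H2IMes) (10 mol %), CH2Cl2 (0.001 M), 40 °C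
Reagents that add atoms: none
Why: Ring-closing metathesis at high dilution forms the 14-membered ring with loss of ethene; the new disubstituted alkene next to the quaternary carbinol carbon forms as the E isomer (the Z isomer would suffer severe allylic strain), and the 1,1-disubstituted electron-poor methylene lactone is a spectator.

**Compound list**
1 | geraniol | CC(C)=CCC/C(C)=C/CO | starting material
2 | (2S,3S)-2,3-epoxy-3,7-dimethyloct-6-en-1-ol | CC(C)=CCC[C@]1(C)O[C@H]1CO | intermediate
3 | (2R,3S)-2,3-epoxy-1-iodo-3,7-dimethyloct-6-ene | CC(C)=CCC[C@]1(C)O[C@H]1CI | intermediate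
4 | (S)-linalool | CC(C)=CCC[C@](C)(O)C=C | intermediate
5 | (3S)-3,7-dimethyl-3-[(triethylsilyl)oxy]octa-1,6-diene | CC(C)=CCC[C@](C)(O[Si](CC)(CC)CC)C=C | intermediate
6 | (4S)-4-methyl-4-[(triethylsilyl)oxy]hex-5-enal | O=CCC[C@](C)(O[Si](CC)(CC)CC)C=C | intermediate (not isolated)
7 | (4S)-4-methyl-4-[(triethylsilyl)oxy]hex-5-en-1-ol | OCCC[C@](C)(O[Si](CC)(CC)CC)C=C | intermediate
8 | (3S)-6-bromo-3-methyl-3-[(triethylsilyl)oxy]hex-1-ene | BrCCC[C@](C)(O[Si](CC)(CC)CC)C=C | intermediate
9 | (E)-but-2-en-1-ol | C/C=C/CO | starting material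
10 | (2S,3S)-2,3-epoxybutan-1-ol | C[C@@H]1O[C@H]1CO | intermediate (not isolated)
11 | triethyl{[(2S,3S)-3-methyloxiran-2-yl]methoxy}silane | C[C@@H]1O[C@H]1CO[Si](CC)(CC)CC | intermediate
12 | {(4S)-4-methyl-4-[(triethylsilyl)oxy]hex-5-en-1-yl}magnesium bromide | Br[Mg]CCC[C@](C)(O[Si](CC)(CC)CC)C=C | intermediate (not isolated)
13 | (2R,3S,7S)-3,7-dimethyl-1,7-bis[(triethylsilyl)oxy]non-8-en-2-ol | CC[Si](CC)(CC)OC[C@H](O)[C@@H](C)CCC[C@](C)(O[Si](CC)(CC)CC)C=C | intermediate
14 | (3S,7S,8R)-3,7-dimethyl-3,8,9-tris[(triethylsilyl)oxy]non-1-ene | CC[Si](CC)(CC)OC[C@H](O[Si](CC)(CC)CC)[C@@H](C)CCC[C@](C)(O[Si](CC)(CC)CC)C=C | intermediate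
15 | (2R,3S,7S)-3,7-dimethyl-2,7-bis[(triethylsilyl)oxy]non-8-enal | O=C[C@H](O[Si](CC)(CC)CC)[C@@H](C)CCC[C@](C)(O[Si](CC)(CC)CC)C=C | intermediate
16 | pent-1-en-4-yne | C=CCC#C | starting material
17 | dimethyl[(1E)-2-methylpenta-1,4-dien-1-yl]alane | C=CC/C(C)=C/[Al](C)C | intermediate (not isolated)
18 | lithium butyl(dimethyl)[(1E)-2-methylpenta-1,4-dien-1-yl]aluminate | [Li+].C=CC/C(C)=C/[Al-](C)(C)CCCC | intermediate (not isolated)
19 | (3E)-4-methylhepta-3,6-dien-1-ol | OCC/C=C(\C)CC=C | intermediate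
20 | (3E)-4-methylhepta-3,6-dienal | O=CC/C=C(\C)CC=C | intermediate
21 | methyl 3-(dimethylamino)propanoate | COC(=O)CCN(C)C | starting material
22 | lithium enolate of methyl 3-(dimethylamino)propanoate | [Li+].COC([O-])=CCN(C)C | intermediate (not isolated)
23 | methyl (5E)-2-[(dimethylamino)methyl]-3-hydroxy-6-methylnona-5,8-dienoate | COC(=O)C(CN(C)C)C(O)C/C=C(\C)CC=C | intermediate
24 | [(5E)-3-hydroxy-2-(methoxycarbonyl)-6-methylnona-5,8-dien-1-yl]trimethylammonium iodide | COC(=O)C(C[N+](C)(C)C)C(O)C/C=C(\C)CC=C.[I-] | intermediate (not isolated)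
25 | methyl (5E)-3-hydroxy-6-methyl-2-methylidenenona-5,8-dienoate | COC(=O)C(=C)C(O)C/C=C(\C)CC=C | intermediate
26 | methyl (2Z,5E)-2-(bromomethyl)-6-methylnona-2,5,8-trienoate | BrC/C(C(=O)OC)=C\C/C=C(\C)CC=C | intermediate
27 | (2R,3S,7S)-2-hydroxy-3,7-dimethyl-7-[(triethylsilyl)oxy]non-8-enal | O=C[C@H](O)[C@@H](C)CCC[C@](C)(O[Si](CC)(CC)CC)C=C | intermediate (not isolated)
28 | methyl (2Z,5E)-2-[(dibromoindiganyl)methyl]-6-methylnona-2,5,8-trienoate (allylindium reagent, drawn as the trivalent indium dibromide) | Br[In](Br)C/C(C(=O)OC)=C\C/C=C(\C)CC=C | intermediate (not isolated)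
29 | methyl (3S,4R,5R,6S,10S)-4,5-dihydroxy-6,10-dimethyl-2-methylidene-3-[(2E)-3-methylhexa-2,5-dien-1-yl]-10-[(triethylsilyl)oxy]dodec-11-enoate | C=C(C(=O)OC)[C@H](C/C=C(\C)CC=C)[C@@H](O)[C@H](O)[C@@H](C)CCC[C@](C)(O[Si](CC)(CC)CC)C=C | intermediate
30 | (4S,5R)-5-{(1R,2S,6S)-1-hydroxy-2,6-dimethyl-6-[(triethylsilyl)oxy]oct-7-en-1-yl}-3-methylidene-4-[(2E)-3-methylhexa-2,5-dien-1-yl]oxolan-2-one | C=C1C(=O)O[C@@H]([C@H](O)[C@@H](C)CCC[C@](C)(O[Si](CC)(CC)CC)C=C)[C@H]1C/C=C(\C)CC=C | intermediate
31 | (1R,2S,6S)-2,6-dimethyl-1-{(2R,3S)-4-methylidene-3-[(2E)-3-methylhexa-2,5-dien-1-yl]-5-oxooxolan-2-yl}-6-[(triethylsilyl)oxy]oct-7-en-1-yl acetate | C=C1C(=O)O[C@@H]([C@H](OC(C)=O)[C@@H](C)CCC[C@](C)(O[Si](CC)(CC)CC)C=C)[C@H]1C/C=C(\C)CC=C | intermediate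
32 | (1R,2S,6S)-6-hydroxy-2,6-dimethyl-1-{(2R,3S)-4-methylidene-3-[(2E)-3-methylhexa-2,5-dien-1-yl]-5-oxooxolan-2-yl}oct-7-en-1-yl acetate | C=C1C(=O)O[C@@H]([C@H](OC(C)=O)[C@@H](C)CCC[C@](C)(O)C=C)[C@H]1C/C=C(\C)CC=C | intermediate
33 | (1R,2S,6S)-6-hydroxy-2,6-dimethyl-1-[(2R,3S)-3-{[(2R,3R)-3-methyl-3-(prop-2-en-1-yl)oxiran-2-yl]methyl}-4-methylidene-5-oxooxolan-2-yl]oct-7-en-1-yl acetate | C=C1C(=O)O[C@@H]([C@H](OC(C)=O)[C@@H](C)CCC[C@](C)(O)C=C)[C@H]1C[C@H]2O[C@]2(C)CC=C | intermediate
34 | CNP0202356.4: 14-membered epoxy cembranolide acetate (lactone O–CH R, lactone β-CH S, CH–OAc R, CH–CH3 S, C(CH3)OH S, oxirane C(CH3) R and CH R, E-alkene) | C=C1C(=O)O[C@H]2[C@H](OC(C)=O)[C@@H](C)CCC[C@](C)(O)/C=C/C[C@@]3(C)O[C@@H]3C[C@@H]12 | target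

**Totals**
Total step count: 21. Longest linear sequence: 15 steps (steps 1–6, 8–10 and 16–21, from geraniol).

**Three steps most likely to fail, with fallbacks**

Step 13 (aldol on the enolisable β,γ-unsaturated aldehyde). If 20 is enolised or isomerised by the lithium enolate, the fallback sets out from aldehyde 20 and comes back at allylic alcohol 25. Methyl propiolate is hydroaluminated with i-Bu2AlH in the presence of N-methylmorpholine N-oxide (THF, 0 °C) to give the α-aluminated acrylate [1-(methoxycarbonyl)ethenyl]bis(2-methylpropyl)alane F1. This non-basic vinyl nucleophile adds to freshly made 20 at 0 °C and gives 25 directly, so the aldehyde never meets an amide base or an ester enolate.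

Step 16 (key allylation: handling of the free α-hydroxy aldehyde and the 1,2-syn selectivity). The fallback sets out from alcohol 13 and bromide 26 and comes back at hydroxy lactone 30; it keeps the same bond construction but uses a stable ether and a Lewis-acid chelate.
- 13 is treated with 4-methoxybenzyl trichloroacetimidate and La(OTf)3 (cat.) to give (3S,7S,8R)-8-[(4-methoxyphenyl)methoxy]-3,7-dimethyl-3,9-bis[(triethylsilyl)oxy]non-1-ene F2.
- Swern oxidation, as in step 10, converts F2 into (2R,3S,7S)-2-[(4-methoxyphenyl)methoxy]-3,7-dimethyl-7-[(triethylsilyl)oxy]non-8-enal F3.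
- 26 is stannylated with Bu3SnLi (THF, −78 °C) to give methyl (2Z,5E)-6-methyl-2-[(tributylstannyl)methyl]nona-2,5,8-trienoate F4.
- MgBr2·OEt2 (CH2Cl2, −20 °C) chelates the aldehyde and ether oxygens of F3, and F4 adds in the SE2′ sense (Keck-type chelation-controlled allylation) to give methyl (3S,4R,5R,6S,10S)-4-hydroxy-5-[(4-methoxyphenyl)methoxy]-6,10-dimethyl-2-methylidene-3-[(2E)-3-methylhexa-2,5-dien-1-yl]-10-[(triethylsilyl)oxy]dodec-11-enoate F5.
- TsOH (cat.) closes F5 to (4S,5R)-5-{(1R,2S,6S)-1-[(4-methoxyphenyl)methoxy]-2,6-dimethyl-6-[(triethylsilyl)oxy]oct-7-en-1-yl}-3-methylidene-4-[(2E)-3-methylhexa-2,5-dien-1-yl]oxolan-2-one F6.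
- DDQ (CH2Cl2, pH 7 buffer) removes the 4-methoxybenzyl group and gives 30.

Step 21 (macrocyclic metathesis of the epoxide-bearing diene). If 33 cyclises poorly, the fallback sets out from 32 and comes back at target 34 by changing the order of the two ring-forming events. 32 is ring-closed first with the same ruthenium catalyst at 0.001 M; the trisubstituted alkene is far less reactive than the two terminal ones. This gives the macrocyclic (E,E)-diene acetate F7. The Shi epoxidation of step 20 is then run on F7, where the trisubstituted alkene is more electron-rich than the hindered disubstituted one, and gives 34.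

**Further compounds**
F1 | step 13 | [1-(methoxycarbonyl)ethenyl]bis(2-methylpropyl)alane | C=C(C(=O)OC)[Al](CC(C)C)CC(C)C
F2 | step 16 | (3S,7S,8R)-8-[(4-methoxyphenyl)methoxy]-3,7-dimethyl-3,9-bis[(triethylsilyl)oxy]non-1-ene | CC[Si](CC)(CC)OC[C@H](OCc1ccc(OC)cc1)[C@@H](C)CCC[C@](C)(O[Si](CC)(CC)CC)C=C
F3 | step 16 | (2R,3S,7S)-2-[(4-methoxyphenyl)methoxy]-3,7-dimethyl-7-[(triethylsilyl)oxy]non-8-enal | O=C[C@H](OCc1ccc(OC)cc1)[C@@H](C)CCC[C@](C)(O[Si](CC)(CC)CC)C=C
F4 | step 16 | methyl (2Z,5E)-6-methyl-2-[(tributylstannyl)methyl]nona-2,5,8-trienoate | CCCC[Sn](CCCC)(CCCC)C/C(C(=O)OC)=C\C/C=C(\C)CC=C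
F5 | step 16 | methyl (3S,4R,5R,6S,10S)-4-hydroxy-5-[(4-methoxyphenyl)methoxy]-6,10-dimethyl-2-methylidene-3-[(2E)-3-methylhexa-2,5-dien-1-yl]-10-[(triethylsilyl)oxy]dodec-11-enoate | C=C(C(=O)OC)[C@H](C/C=C(\C)CC=C)[C@@H](O)[C@H](OCc1ccc(OC)cc1)[C@@H](C)CCC[C@](C)(O[Si](CC)(CC)CC)C=C
F6 | step 16 | (4S,5R)-5-{(1R,2S,6S)-1-[(4-methoxyphenyl)methoxy]-2,6-dimethyl-6-[(triethylsilyl)oxy]oct-7-en-1-yl}-3-methylidene-4-[(2E)-3-methylhexa-2,5-dien-1-yl]oxolan-2-one | C=C1C(=O)O[C@@H]([C@H](OCc2ccc(OC)cc2)[C@@H](C)CCC[C@](C)(O[Si](CC)(CC)CC)C=C)[C@H]1C/C=C(\C)CC=C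
F7 | step 21 | macrocyclic (E,E)-diene acetate (the target with an (E)-trisubstituted alkene in place of the oxirane) | C=C1C(=O)O[C@H]2[C@H](OC(C)=O)[C@@H](C)CCC[C@](C)(O)/C=C/C/C(C)=C/C[C@@H]12
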